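**Strategy.** Ring A is disconnected at C1–C2 and C5–C10. The ten-carbon chain C2–C3–C4(C15)–C5–C6–C7=C11(C12,C13) is the skeleton of (E)-β-ocimene, whose diene C2=C3–C4=C5 needs only C1 and C10 to close ring A. An enantioselective Diels–Alder reaction with a 2-substituted acrolein that carries C14 as the formyl group and C9–C8 as a silyl-protected 2-hydroxyethyl arm delivers all fifteen skeletal carbons, both ring-fusion stereocentres (C5, C10), the C3=C4 alkene for the later diol and the prenyl arm that closes ring B by a carbonyl-ene reaction. A silyl ether is used for this arm because an acetal would be ionised by the strong boron Lewis acid.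

Key step: step 2

Numbering: eudesmane numbering (C1–C15) is used for all atoms; β is the face of the C10 methyl (C14), α the opposite face.

Assumption: by the accepted binding model for 2-substituted acroleins (formyl C–H···O contact, s-trans enal stacked on the phenyl group cis to boron) the (R)-catalyst exposes the re face of C10; if the adduct proved antipodal, the (S)-catalyst would be used.

Step 1
Reactants: 1 4-[(tert-butyldimethylsilyl)oxy]butanal; 2 formaldehyde (37% aqueous)
Product: 3 4-[(tert-butyldimethylsilyl)oxy]-2-methylidenebutanal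
Conditions: aq. CH2O (1.1 equiv), pyrrolidine (10 mol%), EtCO2H (10 mol%), i-PrOH, 45 °C
Reagents that add atoms: formaldehyde (compound 2), C=O
Why: Amine-catalysed α-methylenation (Mannich condensation of the enamine of 1 with formaldehyde, then loss of pyrrolidine) should give the 2-methylene aldehyde, the silyl ether being inert to the buffered medium.

Step 2
Reactants: 3 4-[(tert-butyldimethylsilyl)oxy]-2-methylidenebutanal; 4 (E)-β-ocimene
Product: 5 (1S,2S)-1-{2-[(tert-butyldimethylsilyl)oxy]ethyl}-3-methyl-2-(3-methylbut-2-en-1-yl)cyclohex-3-ene-1-carbaldehyde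
Conditions: 4 (E-rich commercial ocimene, 2.5 equiv), (R)-1-(2-methylphenyl)-3,3-diphenyltetrahydro-1H,3H-pyrrolo[1,2-c][1,3,2]oxazaborole (20 mol%), HN(SO2CF3)2 (17 mol%), CH2Cl2, −78 to −40 °C; Et3N quench at −78 °C
Reagents that add atoms: none
Why: The N-protonated oxazaborolidine binds the formyl oxygen of 3, and the s-cis diene C2=C3–C4=C5 of 4 adds in a concerted, asynchronous [4+2] cycloaddition in which C1–C2 forms ahead of C5–C10. The closest known reaction type is the oxazaborolidinium-catalysed Diels–Alder reaction of 2-alkylacroleins with acyclic and cyclic dienes. Ring A closes by intermolecular six-membered [4+2] annulation, suprafacial on both partners, and keeps the C3=C4 alkene. C10 is set by the catalyst, which shields the si face of the α-carbon so that C5 bonds to its re face; C5 is set relative to C10 by the E geometry of C4=C5 together with endo placement of the bound formyl group, which puts C14 cis to the prenyl arm (later 10β-methyl and 5α-H, the trans-decalin pattern). The step needs ortho orientation, which the alkyl group C6 on the diene terminus should secure by stabilising positive charge at C5 more than the C4 methyl on the central carbon opposes it, and endo selectivity, which an acyclic diene without a bridging methylene allows. Only the conjugated diene should react (the C7=C11 alkene is isolated), the Z isomer of ocimene cannot reach the s-cis conformation and stays behind, and the hindered silyl ether oxygen should not compete for boron.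

Step 3
Reactants: 5 (1S,2S)-1-{2-[(tert-butyldimethylsilyl)oxy]ethyl}-3-methyl-2-(3-methylbut-2-en-1-yl)cyclohex-3-ene-1-carbaldehyde
Product: 8 2-[(1R,2R)-1,3-dimethyl-2-(3-methylbut-2-en-1-yl)cyclohex-3-en-1-yl]ethan-1-ol, via hydrazone 6 (not isolated), via silyl ether 7 (not isolated)
Conditions: N2H4·H2O, KOH, diethylene glycol, 130 then 200 °C; then Bu4NF, THF, rt
Reagents that add atoms: none
Why: Wolff–Kishner reduction (Huang–Minlon procedure) of the non-enolisable neopentyl aldehyde should turn C14 into the methyl group without touching C5 or C10, and fluoride then cleaves the primary silyl ether (any silyl ether already lost in the hot alkali leads to the same alcohol).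

Step 4
Reactants: 8 2-[(1R,2R)-1,3-dimethyl-2-(3-methylbut-2-en-1-yl)cyclohex-3-en-1-yl]ethan-1-ol
Product: 11 (5R,10R)-eudesma-3,11-dien-8-one (C7 epimers), via aldehyde 9 (not isolated), via ene alcohol 10 (not isolated)
Conditions: pyridinium chlorochromate [C5H5NH][CrO3Cl] (2.5 equiv), CH2Cl2, rt
Reagents that add atoms: none
Why: The chlorochromate oxidises the primary alcohol to aldehyde 9, its acidity promotes the carbonyl-ene closure of C8 onto the C7=C11 alkene (the citronellal-to-isopulegol mode, chair transition state with both arms equatorial on ring A, ring fusion inherited from 5), and the secondary alcohol 10 is oxidised in the same flask, as in the known conversion of citronellol into isopulegone; the C7 and C8 configurations do not matter because both centres are erased by step 5.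

Step 5
Reactants: 11 (5R,10R)-eudesma-3,11-dien-8-one (C7 epimers)
Product: 12 (5R,10R)-eudesma-3,7(11)-dien-8-one
Conditions: NaOH, EtOH, rt
Reagents that add atoms: none
Why: Base-mediated isomerisation through the dienolate should move the C11=C12 alkene into conjugation (isopulegone-to-pulegone type) to give the thermodynamically favoured tetrasubstituted s-cis enone, C5 and C10 being non-enolisable.

Step 6
Reactants: 12 (5R,10R)-eudesma-3,7(11)-dien-8-one
Product: 13 (3R,4S,5R,10R)-3α,4α-dihydroxyeudesm-7(11)-en-8-one
Conditions: OsO4 (2 mol%), N-methylmorpholine N-oxide, acetone/H2O, rt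
Reagents that add atoms: osmium tetroxide, O=[Os](=O)(=O)=O; N-methylmorpholine N-oxide, C[N+]1([O-])CCOCC1; water, O
Why: Catalytic OsO4 cis-dihydroxylation should take the electron-rich trisubstituted C3=C4 alkene in preference to the electron-poor tetrasubstituted enone alkene and add from the α-face, away from the axial C10 methyl, which sets C4 (4α-OH, 4β-CH3) and gives the 3α,4α-diol.

Step 7
Reactants: 13 (3R,4S,5R,10R)-3α,4α-dihydroxyeudesm-7(11)-en-8-one
Product: 14 (4S,5R,10R)-4α-hydroxyeudesm-7(11)-ene-3,8-dione
Conditions: 2-iodoxybenzoic acid (IBX), DMSO, rt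
Reagents that add atoms: none
Why: IBX oxidises the secondary axial 3α-hydroxyl of a 1,2-diol to the α-ketol without C–C cleavage, the tertiary 4α-hydroxyl being inert; the ketol is used directly to avoid α-ketol rearrangement.

Step 8
Reactants: 14 (4S,5R,10R)-4α-hydroxyeudesm-7(11)-ene-3,8-dione
Product: 15 (3S,4S,5R,10R)-3β,4α-dihydroxyeudesm-7(11)-en-8-one
Conditions: NaBH4 (1 equiv), MeOH/CH2Cl2, −78 °C
Reagents that add atoms: none
Why: Borohydride reduction should take the saturated, α-oxygenated C3 ketone faster than the hindered conjugated C8 enone, and hydride should enter axially from the α-face because the axial 4β-methyl blocks the β-face, giving the equatorial 3β-alcohol (net inversion at C3).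

Step 9
Reactants: 15 (3S,4S,5R,10R)-3β,4α-dihydroxyeudesm-7(11)-en-8-one; 16 angelic acid
Product: 18 (3S,4S,5R,10R)-3β-angeloyloxy-4α-hydroxyeudesm-7(11)-en-8-one, via mixed anhydride 17 (not isolated)
Conditions: 16, 2,4,6-Cl3C6H2COCl, Et3N, toluene, rt; then 15, 80 °C
Reagents that add atoms: angelic acid (compound 16), C/C=C(/C)C(=O)O
Why: Yamaguchi esterification through mixed anhydride 17 should acylate only the secondary 3β-hydroxyl (the tertiary 4α-hydroxyl is unreactive), and leaving out a nucleophilic pyridine catalyst avoids Z-to-E isomerisation of the angelate to the tiglate.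

Step 10
Reactants: 18 (3S,4S,5R,10R)-3β-angeloyloxy-4α-hydroxyeudesm-7(11)-en-8-one
Product: 19 (3S,4S,5R,10R)-3β-angeloyloxy-4α-hydroxy-11-hydroperoxyeudesm-6-en-8-one (CNP0161122.1)
Conditions: O2, visible light, 5,10,15,20-tetraphenylporphyrin (cat.), CH2Cl2, 0 °C
Reagents that add atoms: dioxygen (as singlet oxygen), O=O
Why: Schenck ene reaction of singlet oxygen with the s-cis isopropylidene ketone: as with pulegone-type enones, oxygen should bond to the β-carbon C11 and hydrogen should be taken from C6, the group geminal to the carbonyl on C7, which shifts the alkene to C6=C7; no stereocentre is created and the electron-poor angelate alkene should react far more slowly.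

**Compound list**

1 | 4-[(tert-butyldimethylsilyl)oxy]butanal | O=CCCCO[Si](C)(C)C(C)(C)C | starting material
2 | formaldehyde (37% aqueous solution) | C=O | starting material
3 | 4-[(tert-butyldimethylsilyl)oxy]-2-methylidenebutanal | C=C(C=O)CCO[Si](C)(C)C(C)(C)C | intermediate
4 | (E)-β-ocimene, (3E)-3,7-dimethylocta-1,3,6-triene | C=C/C(C)=C/CC=C(C)C | starting material
5 | (1S,2S)-1-{2-[(tert-butyldimethylsilyl)oxy]ethyl}-3-methyl-2-(3-methylbut-2-en-1-yl)cyclohex-3-ene-1-carbaldehyde; formyl (C14) cis to prenyl; ring C1 = C10, ring C2 = C5 | C1=C(C)[C@H](CC=C(C)C)[C@@](C=O)(CCO[Si](C)(C)C(C)(C)C)CC1 | intermediate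
6 | (E)-hydrazone of 5 at C14, formed in the flask | C1=C(C)[C@H](CC=C(C)C)[C@@](/C=N/N)(CCO[Si](C)(C)C(C)(C)C)CC1 | intermediate
7 | tert-butyl{2-[(1R,2R)-1,3-dimethyl-2-(3-methylbut-2-en-1-yl)cyclohex-3-en-1-yl]ethoxy}dimethylsilane, formed in the flask (same geometry as 5; the labels change with the priorities) | C1=C(C)[C@H](CC=C(C)C)[C@@](C)(CCO[Si](C)(C)C(C)(C)C)CC1 | intermediate
8 | 2-[(1R,2R)-1,3-dimethyl-2-(3-methylbut-2-en-1-yl)cyclohex-3-en-1-yl]ethan-1-ol | C1=C(C)[C@H](CC=C(C)C)[C@@](C)(CCO)CC1 | intermediate
9 | 2-[(1R,2R)-1,3-dimethyl-2-(3-methylbut-2-en-1-yl)cyclohex-3-en-1-yl]acetaldehyde, formed in the flask | C1=C(C)[C@H](CC=C(C)C)[C@@](C)(CC=O)CC1 | intermediate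
10 | (5R,10R)-eudesma-3,11-dien-8-ol, trans-fused, mixture of C7 and C8 epimers, formed in the flask | CC1=CCC[C@]2(C)CC(O)C(C(C)=C)C[C@@H]12 | intermediate
11 | (5R,10R)-eudesma-3,11-dien-8-one, mixture of C7 epimers | CC1=CCC[C@]2(C)CC(=O)C(C(C)=C)C[C@@H]12 | intermediate
12 | (5R,10R)-eudesma-3,7(11)-dien-8-one | CC1=CCC[C@]2(C)CC(=O)C(=C(C)C)C[C@@H]12 | intermediate
13 | (3R,4S,5R,10R)-3α,4α-dihydroxyeudesm-7(11)-en-8-one | O[C@@H]1CC[C@]2(C)CC(=O)C(=C(C)C)C[C@H]2[C@]1(C)O | intermediate
14 | (4S,5R,10R)-4α-hydroxyeudesm-7(11)-ene-3,8-dione | O=C1CC[C@]2(C)CC(=O)C(=C(C)C)C[C@H]2[C@]1(C)O | intermediate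
15 | (3S,4S,5R,10R)-3β,4α-dihydroxyeudesm-7(11)-en-8-one | O[C@H]1CC[C@]2(C)CC(=O)C(=C(C)C)C[C@H]2[C@]1(C)O | intermediate
16 | angelic acid, (Z)-2-methylbut-2-enoic acid | C/C=C(/C)C(=O)O | starting material
17 | (Z)-2-methylbut-2-enoic 2,4,6-trichlorobenzoic anhydride, formed in the flask | C/C=C(/C)C(=O)OC(=O)c1c(Cl)cc(Cl)cc1Cl | intermediate
18 | (3S,4S,5R,10R)-3β-angeloyloxy-4α-hydroxyeudesm-7(11)-en-8-one | C/C=C(/C)C(=O)O[C@H]1CC[C@]2(C)CC(=O)C(=C(C)C)C[C@H]2[C@]1(C)O | intermediate
19 | (3S,4S,5R,10R)-3β-angeloyloxy-4α-hydroxy-11-hydroperoxyeudesm-6-en-8-one | C/C=C(/C)C(=O)O[C@H]1CC[C@]2(C)CC(=O)C(C(C)(C)OO)=C[C@H]2[C@]1(C)O | target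

**Totals.** Total step count: 10. Longest linear sequence: 10 steps (1 to 19; 4 enters at step 2 and 16 at step 9).

**Steps most likely to fail**

Step 2. The diene may add in the reversed orientation (C5 to C1), because the C4 methyl works against the directing effect of C6. The formyl group may take the exo position, the trisubstituted diene may turn over slowly, or face discrimination may erode. Fallback: setting out from 3 and 4, the cycloaddition is promoted by the achiral Lewis acid Me2AlCl (CH2Cl2, −78 to −20 °C), where temperature and stoichiometry can be tuned for orientation and endo control alone. This gives the racemate, that is 5 together with its mirror image (1R,2R)-1-{2-[(tert-butyldimethylsilyl)oxy]ethyl}-3-methyl-2-(3-methylbut-2-en-1-yl)cyclohex-3-ene-1-carbaldehyde F1. The two are separated by preparative chromatography on a chiral stationary phase (amylose tris(3,5-dimethylphenylcarbamate), supercritical CO2/MeOH). The route is rejoined at compound 5, with absolute configuration controlled by resolution instead of catalysis.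

Step 4. Under the acidic chromium reagent, aldehyde 9 may be captured stepwise by the ring alkene C3=C4 (Prins closure across ring A), or may be over-oxidised before the ene closure. Fallback: setting out from 8, the three events are separated and the ring closure is changed from an acid-driven cyclisation to a concerted, aluminium-templated ene reaction. Oxidation with Dess–Martin periodinane gives aldehyde 9, which is isolated. Me2AlCl (CH2Cl2, −78 °C), a Lewis acid that scavenges protons and so suppresses cationic Prins pathways, should give ene alcohol 10 through the chair transition state open only to the prenyl arm. A second Dess–Martin oxidation gives 11, where the route is rejoined; no compound outside the list is made (F0).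

Step 9. Acylation of the hindered 3β-hydroxyl next to the quaternary C4 may be slow, and forcing it may isomerise the angelate (Z) to the tiglate (E). Fallback: setting out from 15, the Z alkene is built on the ester instead of being carried in. Esterification (EDC·HCl, 4-(dimethylamino)pyridine, CH2Cl2) with 2-[bis(2,2,2-trifluoroethoxy)phosphoryl]propanoic acid gives 3β-{2-[bis(2,2,2-trifluoroethoxy)phosphoryl]propanoyloxy}-4α-hydroxyeudesm-7(11)-en-8-one F2. Still–Gennari olefination (KN(SiMe3)2, 18-crown-6, THF, −78 °C, then acetaldehyde) should then give the Z-configured 2-methylbut-2-enoate, that is 18, where the route is rejoined.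

**Further compounds**

F1 | step 2 | (1R,2R)-1-{2-[(tert-butyldimethylsilyl)oxy]ethyl}-3-methyl-2-(3-methylbut-2-en-1-yl)cyclohex-3-ene-1-carbaldehyde (enantiomer of 5) | C1=C(C)[C@@H](CC=C(C)C)[C@](C=O)(CCO[Si](C)(C)C(C)(C)C)CC1
F0 | step 4 | none | none
F2 | step 9 | 3β-{2-[bis(2,2,2-trifluoroethoxy)phosphoryl]propanoyloxy}-4α-hydroxyeudesm-7(11)-en-8-one (epimers at the phosphonate carbon) | CC(P(=O)(OCC(F)(F)F)OCC(F)(F)F)C(=O)O[C@H]1CC[C@]2(C)CC(=O)C(=C(C)C)C[C@H]2[C@]1(C)O
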